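I start from the constants and the settings of the flasks.

    starting complex + incoming ligand ⇌ leaving ligand + complex with one exchanged (K1 = 0.41, k1 = 0.27 /M/s, Ea1 = 57.0 kJ/mol, ΔH1 = −17.0 kJ/mol)
    complex with one exchanged + incoming ligand ⇌ leaving ligand + complex with two exchanged (K2 = 23, k2 = 0.068 /M/s, Ea2 = 51.0 kJ/mol, ΔH2 = −78.0 kJ/mol)
    complex with two exchanged + incoming ligand ⇌ leaving ligand + complex with three exchanged (K3 = 52, k3 = 0.098 /M/s, Ea3 = 81.0 kJ/mol, ΔH3 = −19.0 kJ/mol)
    2 incoming ligand → self-condensation product (k4 = 0.023 /M/s, Ea4 = 86.0 kJ/mol)
    incoming ligand ⇌ dormant form (K5 = 1.4, k5 = 3.1 × 10⁻⁴ /s, Ea5 = 103 kJ/mol, ΔH5 = −39.0 kJ/mol)
    (constants at 100 °C)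

| flask | starting complex | incoming ligand | leaving ligand | temperature | time | remark |
|---|---|---|---|---|---|---|
| maple | 0.050 M (in portions, 2, over 3.0 h) | 0.100 M | 0.100 M | 100 °C | 4.0 h | first portion at the start, last at 3.0 h |
| elm | 0.050 M (fed, over 20 min) | 0.100 M | 0.100 M | 100 °C | 4.0 h | all else is in the flask from the start; the feed brings no volume worth counting |
| larch | 0.050 M (fed, over 3.0 h) | 0.100 M | 0.100 M |  | 4.0 h | the addition at 60 °C, then warmed to 100 °C; the feed brings no volume worth counting |
| birch | 0.050 M (fed, over 3.0 h) | 0.100 M | 0.100 M | 100 °C | 4.0 h | all else is in the flask from the start; the feed brings no volume worth counting |
| ash | 0.050 M | 0.100 M | 0.100 M | 100 °C | 4.0 h | everything together at the start |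

- a doubled species enters its step squared and goes two at a time
- the constants hold at 100 °C; other temperatures follow from the activation energies and enthalpies

- the flask with the highest share of complex with one exchanged in complex with one exchanged plus complex with two exchanged ("all alike" if they lie within 1.5 percentage points) (maple / elm / larch / birch / ash / all alike)
- share of complex with one exchanged in complex with one exchanged plus complex with two exchanged at the end, maple
- share of complex with one exchanged in complex with one exchanged plus complex with two exchanged at the end, elm
- share of complex with one exchanged in complex with one exchanged plus complex with two exchanged at the end, larch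
- share of complex with one exchanged in complex with one exchanged plus complex with two exchanged at the end, birch
- share of complex with one exchanged in complex with one exchanged plus complex with two exchanged at the end, ash

1. The bench rule of thumb for an exchange is that the ratio of the two complexes follows the ratio of the two ligands. If the second exchange stands at quasi-equilibrium, [complex with two exchanged]/[complex with one exchanged] = q, with q = K2[incoming ligand]/[leaving ligand], and the share asked for is 1/(1+q). So I need [incoming ligand] at the end, and I reckon it as a fraction left.

2. The first half-life of incoming ligand by self-condensation alone is 3.62 min, far shorter than the 3.0 h of the birch feed. So in birch I count condensation as the loss of incoming ligand and let the complex arrive in what remains.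

3. In birch the dormant form relaxes with a half-life of 0.362 h, longer than the condensation half-life at the charge, so at the start free and dormant ligand are out of balance. As a rough simplification I still treat them as one pool, equal to (1+K5)[incoming ligand]. Self-condensation takes from this pool at a rate in [incoming ligand] squared, so the reciprocal of the pool grows linearly in time. Over the run it grows by 11.5 times its starting value, which leaves 8.00 % of the pool.

4. Dividing by 1+K5 gives the free fraction left, the part of the charged incoming ligand still free at the end: 3.33 %. At that free amount the condensation half-life is 1.81 h, longer than the relaxation half-life, so the simplification suits the end of the run better than its start, and the figure stays an estimate.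

5. With [leaving ligand] taken at its charge, q = 0.767, so for birch I commit to 56.6 %.

6. The border has two sides. First, the second exchange must relax after the last arrival. With both directions counted at these concentrations, its half-life is 22.1 min, shorter than the 60.0 min birch has after its feed.

Second, there must be little complex with three exchanged to come back. The ratio of the return constants, (k3/K3)/(k2/K2), is 0.637, below one, so a stock of that complex returns more slowly than complex with two exchanged does and keeps refilling it.

In ash the forward half-lives at the charged concentrations, 1.7 min and 1.2 min, are shorter than the condensation half-life, so that stock forms early. I put ash beyond the border and give it no number.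

7. The forecast names birch and gives 32 % for maple, 38 % for elm, 4 % for larch, 60 % for birch and 18 % for ash. Its ground is that “the later the complex arrives the less it advances”. We differ on ash, where it gives a number and I give none.

8. The simulation gives 41.8 % for maple, 45.4 % for elm, 24.5 % for larch, 60.2 % for birch and 34.7 % for ash. Birch stands highest. Ash lies below the rule's figure and above the forecast's.

9. In birch, free incoming ligand reads 2.78 % of its charge against my 3.33 %, and [dormant form]/[incoming ligand] reads 1.79 against the 1.4 of the pool. The neighbouring flask is birch with 0.040 M of leaving ligand. The free fraction left contains no leaving ligand, so I carry 3.33 % across unchanged. Leaving ligand there reads 118 % of its own smaller charge, which makes q = 1.63 and the share 38.1 %. That neighbouring flask reads free incoming ligand at 2.27 % of its charge and a share of 54.9 %.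

Its constants belong to no real substance; the run is a simulation.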